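(The numbers are those of an exercise; the run is a simulation.)

The constants of coupling and dimerisation, 29 /M/s and 5.4 /M/s, headed the agenda, with this flask under them.

solid substrate 0.0020 M; partner 1.50 equiv; protic impurity 0.0400 mM; time 10 min

    solid substrate ⇌ dissolved substrate, rate k1*(cs1 - [dissolved substrate]) while solid is left; crystals form when [dissolved substrate] > cs1 (cs1 = 0.74 mM, k1 = 0.012 /s)
    dissolved substrate + partner → target (k2 = 29 /M/s)
    solid product ⇌ target, rate k3*(cs3 - [target]) while solid is left; crystals form when [target] > cs3 (cs3 = 0.91 mM, k3 = 0.15 /s)
    partner + protic impurity → quenched reagent (k4 = 160 /M/s)
    2 partner → homo dimer (k5 = 5.4 /M/s)
    partner ⇌ dormant form (K6 = 0.74, k6 = 0.010 /s)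

- target is meant together with its solid product
- where a step has two of a species, its rate is k times that concentration squared, and two are used at each turn
- solid, in amounts per volume of the solution: solid substrate, solid product
- at the start none of the solid substrate is in solution
- run time (flask): 10 min

- target and solid product together at 10 min, in percent of the solid substrate charged
- the change that raises the amount of target and solid product together at 10 min, in percent of the solid substrate charged most ("none" if none brings more than 2 percentage points) (Monday's / Wednesday's / Friday's / Thursday's / none)
- amount of target and solid product together at 10 min, in percent of the solid substrate charged, after Wednesday's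

- Monday's: doubling the dissolution coefficient of step 1, all else as stated
- Wednesday's: doubling the amount of partner, all else as stated
- Friday's: doubling the solubility in step 3, all else as stated
- Thursday's: doubling the solubility in step 1, all else as stated

The process chemist opened with the end state: the protic impurity takes its 0.0400 mM of partner and leaves 2.96 mM, which coupling and dimerisation then share. The kineticist wanted that share as one quantity. At a partner concentration where the two steps consume partner equally, c(dissolved substrate) stands at 0.372 times c(partner). She set dissolution equal to coupling there and solved for the crossover concentration c× = 0.723 mM, the partner concentration at which coupling and dimerisation consume partner equally, with dissolved substrate taken as quasi-steady. That level of dissolved substrate is 0.269 mM, below the solubility 0.74 mM.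

Holding it and integrating both losses, she obtained target made = c× ln(1 + available partner/c×), which is 1.18 mM, or 58.9%. The process chemist noted that this is less than the 0.0020 M of solid substrate charged, so in this reckoning partner, though charged at 1.50 equiv, is the limiting reagent. Partner's lifetime against coupling at that level is 2.13 min, and 10 min is 4.69 such lifetimes, so the end state should be close. The dormant form was left out of the reckoning; its relaxation half-life is 0.491 min, shorter than that lifetime.

For the changes, the same formula gives 80.4% after Wednesday's. Thursday's moves c× to 1.09 mM and the yield to 71.6%. Monday's moves c× to 0.934 mM and the yield to 66.7%. Friday's solubility does not appear in the formula. The meeting therefore chose Wednesday's.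

The forecast gave 59% (52% to 66%), Wednesday's as best, and 77% (68% to 86%) after it, holding that faster dissolution helps “since partner limits”.

The simulation gives 57.8%, with Wednesday's best at 14 percentage points, then Thursday's at 12 points, Monday's at 9.2 points and Friday's at 0 points; after Wednesday's the flask gives 71.9%.

The neighbour flask with 3.80 equiv of partner keeps c× at 0.723 mM, since the partner charge does not enter it. Its available partner is 7.56 mM, so the reckoning gives 88.2%. That flask holds 75.8% of target and solid product together, 12 points below the reckoning, a wider gap than the 8.5 points after Wednesday's. In that flask solid substrate stands at 0% and dissolved substrate at 24.2%.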